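**Retrosynthetic overview**

1. The target is read as a (2R)-2H-chromen-6-ol joined through an (E)-trisubstituted alkene to a (5R)-3,5-disubstituted furan-2(5H)-one. The last two operations are desilylation and a catalyst-controlled 1,3-proton shift (C3–H to C5–H) on the β,γ-unsaturated furan-2(3H)-one.
2. Key disconnection: the furanone ring is cut at C2–C3 and at O1–C5, which removes O1–C2(=O) as one molecule of CO2 and leaves an acyclic propargylic mesylate. This is possible because ring atoms C3–C4–C5 stand at the oxidation level of a propargyl/alkyne unit, O1–C2(=O) is exactly CO2, and the C5 stereocentre is linked to C3 by a prototropic shift, so it can be set after the ring is closed.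
3. The skipped enyne is cut between the alkyne and the allylic CH2 (copper-mediated alkyne–allyl coupling) into a racemic C9 alkynol and a chromene-bearing (E)-allylic bromide.
4. The chromene is cut at the aryl–O bond (SNAr of (R)-linalool alkoxide on a 2-fluorobenzaldehyde, quaternary centre from the chiral pool) and at C3=C4 (ring-closing metathesis). The allylic bromide arises by SeO2 oxidation of the (E)-methyl group.
5. Ring order: benzene ring (bought), then the pyran ring of the chromene (step 5), then the furanone ring (step 12).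

Key step: step 12

Assumption: in step 13 the cupreine-derived catalyst is taken to return the proton to the face of C5 that gives (5R); if the sense is the opposite, its pseudo-enantiomer 9-O-benzylcupreidine is used under the same conditions.

**Route**

Step 1
Reactants: 1 4-fluoro-3-methylphenol
Product: 2 (4-fluoro-3-methylphenoxy)triisopropylsilane
Conditions: i-Pr3SiCl, imidazole, DMF, 23 °C
Reagents that add atoms: triisopropylsilyl chloride, CC(C)[Si](Cl)(C(C)C)C(C)C
Why: Imidazole-promoted O-silylation gives a bulky silyl ether that should survive alkoxides and organometallics in the later steps and, unlike a small ether, does not direct metalation to its own ortho positions.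

Step 2
Reactants: 2 (4-fluoro-3-methylphenoxy)triisopropylsilane
Product: 4 2-fluoro-3-methyl-5-(triisopropylsilyloxy)benzaldehyde, via aryllithium 3 (not isolated)
Conditions: s-BuLi, TMEDA, THF, −78 °C; then DMF; aq. NH4Cl
Reagents that add atoms: N,N-dimethylformamide, CN(C)C=O
Why: Fluorine-directed ortho-lithiation (directed ortho-metalation) should take place at the only free position next to fluorine, and formylation of the aryllithium with DMF installs the aldehyde that activates the fluoride for step 3 and later becomes C4 of the chromene.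

Step 3
Reactants: 4 2-fluoro-3-methyl-5-(triisopropylsilyloxy)benzaldehyde; 5 (R)-linalool
Product: 7 2-{[(3R)-3,7-dimethylocta-1,6-dien-3-yl]oxy}-3-methyl-5-(triisopropylsilyloxy)benzaldehyde, via potassium (R)-linalyl oxide 6 (not isolated)
Conditions: 5, KN(SiMe3)2, THF, 0 °C; then 4, 0 → 40 °C
Reagents that add atoms: none
Why: Nucleophilic aromatic substitution (addition–elimination) of the ortho-formyl-activated fluoride by the tertiary alkoxide forms the aryl–O bond without touching the C–O bond of linalool, so its (R) centre becomes C2 of the chromene with retention.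

Step 4
Reactants: 7 2-{[(3R)-3,7-dimethylocta-1,6-dien-3-yl]oxy}-3-methyl-5-(triisopropylsilyloxy)benzaldehyde
Product: 8 {4-{[(3R)-3,7-dimethylocta-1,6-dien-3-yl]oxy}-3-ethenyl-5-methylphenoxy}triisopropylsilane
Conditions: Ph3PCH3Br, KOt-Bu, THF, 0 °C
Reagents that add atoms: methyltriphenylphosphonium bromide, C[P+](c1ccccc1)(c1ccccc1)c1ccccc1.[Br-]
Why: Wittig methylenation of the non-enolisable aryl aldehyde gives the styrene needed for ring closure.

Step 5
Reactants: 8 {4-{[(3R)-3,7-dimethylocta-1,6-dien-3-yl]oxy}-3-ethenyl-5-methylphenoxy}triisopropylsilane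
Product: 9 (2R)-2,8-dimethyl-2-(4-methylpent-3-en-1-yl)-6-(triisopropylsilyloxy)-2H-chromene
Conditions: RuCl2(=CHPh)(PCy3)2 (first-generation Grubbs catalyst, 5 mol %), CH2Cl2 (5 mM), 40 °C
Reagents that add atoms: none
Why: Ring-closing olefin metathesis between the two monosubstituted alkenes closes the pyran ring with loss of ethene, and the phosphine-only ruthenium carbene is chosen because it engages the trisubstituted side-chain alkene only slowly.

Step 6
Reactants: 9 (2R)-2,8-dimethyl-2-(4-methylpent-3-en-1-yl)-6-(triisopropylsilyloxy)-2H-chromene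
Product: 10 (2E)-5-[(2R)-2,8-dimethyl-6-(triisopropylsilyloxy)-2H-chromen-2-yl]-2-methylpent-2-en-1-ol
Conditions: SeO2 (0.3 equiv), t-BuOOH, salicylic acid (cat.), CH2Cl2, 23 °C
Reagents that add atoms: tert-butyl hydroperoxide, CC(C)(C)OO
Why: Selenium dioxide allylic oxidation (ene reaction followed by [2,3]-sigmatropic shift) is known to hydroxylate the (E)-methyl group of a terminal isopropylidene unit, and the chromene alkene has no allylic hydrogen that could compete.

Step 7
Reactants: 10 (2E)-5-[(2R)-2,8-dimethyl-6-(triisopropylsilyloxy)-2H-chromen-2-yl]-2-methylpent-2-en-1-ol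
Product: 11 (2R)-2-[(3E)-5-bromo-4-methylpent-3-en-1-yl]-2,8-dimethyl-6-(triisopropylsilyloxy)-2H-chromene
Conditions: CBr4, PPh3, CH2Cl2, −20 °C
Reagents that add atoms: carbon tetrabromide, BrC(Br)(Br)Br
Why: The Appel reaction converts the primary allylic alcohol into the bromide under neutral conditions without change of the (E) geometry.

Step 8
Reactants: 12 5-bromo-2-methylpent-2-ene; 13 3-(trimethylsilyl)prop-2-ynal
Product: 15 7-methyl-1-(trimethylsilyl)oct-6-en-1-yn-3-ol (racemic), via homoprenylmagnesium bromide 14 (not isolated)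
Conditions: 12, Mg, THF, 40 °C; then 13, −78 → 0 °C; aq. NH4Cl
Reagents that add atoms: none
Why: Grignard 1,2-addition to the ynal gives the propargylic carbinol, which may be racemic because this centre is erased in steps 12 and 13.

Step 9
Reactants: 15 7-methyl-1-(trimethylsilyl)oct-6-en-1-yn-3-ol (racemic)
Product: 16 7-methyloct-6-en-1-yn-3-ol (racemic)
Conditions: K2CO3 (0.2 equiv), MeOH, 23 °C
Reagents that add atoms: none
Why: Carbonate-catalysed methanolysis cleaves the C(sp)–Si bond (protodesilylation) and leaves the alcohol and the alkene untouched.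

Step 10
Reactants: 11 (2R)-2-[(3E)-5-bromo-4-methylpent-3-en-1-yl]-2,8-dimethyl-6-(triisopropylsilyloxy)-2H-chromene; 16 7-methyloct-6-en-1-yn-3-ol (racemic)
Product: 17 (10E)-13-[(2R)-2,8-dimethyl-6-(triisopropylsilyloxy)-2H-chromen-2-yl]-2,10-dimethyltrideca-2,10-dien-7-yn-6-ol (both C6 epimers)
Conditions: CuI (10 mol %), n-Bu4NI (10 mol %), K2CO3, DMF, 23 °C
Reagents that add atoms: none
Why: Copper acetylide allylation (SN2 coupling of the monovalent copper acetylide with a primary allylic bromide) joins the two fragments as a skipped enyne, keeps the (E) alkene and tolerates the free hydroxyl group.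

Step 11
Reactants: 17 (10E)-13-[(2R)-2,8-dimethyl-6-(triisopropylsilyloxy)-2H-chromen-2-yl]-2,10-dimethyltrideca-2,10-dien-7-yn-6-ol (both C6 epimers)
Product: 18 (10E)-13-[(2R)-2,8-dimethyl-6-(triisopropylsilyloxy)-2H-chromen-2-yl]-2,10-dimethyltrideca-2,10-dien-7-yn-6-yl methanesulfonate (both C6 epimers)
Conditions: MsCl, Et3N, CH2Cl2, −78 °C (crude 18 used at once)
Reagents that add atoms: methanesulfonyl chloride, CS(=O)(=O)Cl
Why: Mesylation turns the propargylic hydroxyl into the leaving group that the palladium-mediated umpolung of step 12 needs.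

Step 12
Reactants: 18 (10E)-13-[(2R)-2,8-dimethyl-6-(triisopropylsilyloxy)-2H-chromen-2-yl]-2,10-dimethyltrideca-2,10-dien-7-yn-6-yl methanesulfonate (both C6 epimers)
Product: 21 5-{(2E)-5-[(2R)-2,8-dimethyl-6-(triisopropylsilyloxy)-2H-chromen-2-yl]-2-methylpent-2-en-1-yl}-3-(4-methylpent-3-en-1-yl)furan-2(3H)-one (both C3 epimers), via allenylzinc 19 (not isolated), via zinc alkynoate 20 (not isolated)
Conditions: Pd(OAc)2 (5 mol %), PPh3 (5 mol %), Et2Zn (3 equiv), CO2 (1 atm), THF, −20 → 23 °C; then H2O (10 equiv), AgOSO2CF3 (15 mol %), 23 °C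
Reagents that add atoms: carbon dioxide, O=C=O
Why: Proposed new method: zerovalent palladium (formed from Pd(OAc)2, PPh3 and Et2Zn) should ionise the propargylic mesylate in an anti-SN2′ sense and ethyl transfer from zinc should turn the allenylpalladium species into allenyl(ethyl)zinc 19, with zinc on the former alkyne carbon that is to become C5; CO2 should then be taken up through a six-membered SE2′ transition state at the other allene terminus, the carbon that carried the mesylate, which forms the C2–C3 bond and gives zinc alkynoate 20. After water has destroyed the remaining ethyl–zinc bonds, monovalent silver should activate the alkyne for anti-attack of the carboxylate oxygen at C5 and protodeargentation at C4, so that the O1–C5 bond and the ring are formed in the same flask. The closest known reaction types are the Pd/Et2Zn umpolung of propargylic mesylates to allenylzinc reagents that add to aldehydes at this same carbon, the Pd/Et2Zn carboxylation of allylic alcohols under 1 atm of CO2, and the silver-catalysed cycloisomerisation of 3-alkynoic acids to furan-2(3H)-ones; their union on one propargylic substrate is what is new. The single ring is closed in the 5-endo-dig mode (4-exo-dig is too strained), and the only new stereocentre, C3, is left uncontrolled on purpose because step 13 moves its hydrogen to C5, where both C3 epimers converge. The selectivity that the step needs is SE2′ and not SE2 capture of CO2, secured by the cyclic transition state with zinc on the sp2 carbon that the position of the mesylate dictates, and ring closure before any base-induced shift of the triple bond to the allenoate, secured by keeping the acid as its zinc carboxylate, whose C3–H is not acidic.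

Step 13
Reactants: 21 5-{(2E)-5-[(2R)-2,8-dimethyl-6-(triisopropylsilyloxy)-2H-chromen-2-yl]-2-methylpent-2-en-1-yl}-3-(4-methylpent-3-en-1-yl)furan-2(3H)-one (both C3 epimers)
Product: 22 (5R)-5-{(2E)-5-[(2R)-2,8-dimethyl-6-(triisopropylsilyloxy)-2H-chromen-2-yl]-2-methylpent-2-en-1-yl}-3-(4-methylpent-3-en-1-yl)furan-2(5H)-one
Conditions: 9-O-benzylcupreine (5 mol %), CH2Cl2, −20 °C
Reagents that add atoms: none
Why: Proton-transfer catalysis (asymmetric olefin isomerisation of a β,γ- to an α,β-unsaturated butenolide) is known for 5-alkylfuran-2(3H)-ones: the quinuclidine nitrogen should remove H-3 to give a hydrogen-bonded 2-oxidofuran ion pair and return the proton to one face of C5, which sets (5R) under catalyst control while conjugation with the lactone carbonyl drives the shift.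

Step 14
Reactants: 22 (5R)-5-{(2E)-5-[(2R)-2,8-dimethyl-6-(triisopropylsilyloxy)-2H-chromen-2-yl]-2-methylpent-2-en-1-yl}-3-(4-methylpent-3-en-1-yl)furan-2(5H)-one
Product: 23 2'-epi-tuberatolide B
Conditions: n-Bu4NF, AcOH (1:1), THF, 0 °C
Reagents that add atoms: none
Why: Buffered fluoride cleaves the aryl silyl ether (desilylation), and the acetic acid should keep the medium from epimerising C5 or opening the lactone.

**Compound list**

1 | 4-fluoro-3-methylphenol | Cc1cc(O)ccc1F | starting material
2 | (4-fluoro-3-methylphenoxy)triisopropylsilane | Cc1cc(O[Si](C(C)C)(C(C)C)C(C)C)ccc1F | intermediate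
3 | [2-fluoro-3-methyl-5-(triisopropylsilyloxy)phenyl]lithium | Cc1cc(O[Si](C(C)C)(C(C)C)C(C)C)cc([Li])c1F | intermediate (not isolated)
4 | 2-fluoro-3-methyl-5-(triisopropylsilyloxy)benzaldehyde | Cc1cc(O[Si](C(C)C)(C(C)C)C(C)C)cc(C=O)c1F | intermediate
5 | (R)-linalool = (3R)-3,7-dimethylocta-1,6-dien-3-ol | C=C[C@](C)(O)CCC=C(C)C | starting material
6 | potassium (3R)-3,7-dimethylocta-1,6-dien-3-olate | C=C[C@](C)([O-])CCC=C(C)C.[K+] | intermediate (not isolated)
7 | 2-{[(3R)-3,7-dimethylocta-1,6-dien-3-yl]oxy}-3-methyl-5-(triisopropylsilyloxy)benzaldehyde | C=C[C@](C)(Oc1c(C=O)cc(O[Si](C(C)C)(C(C)C)C(C)C)cc1C)CCC=C(C)C | intermediate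
8 | {4-{[(3R)-3,7-dimethylocta-1,6-dien-3-yl]oxy}-3-ethenyl-5-methylphenoxy}triisopropylsilane | C=C[C@](C)(Oc1c(C=C)cc(O[Si](C(C)C)(C(C)C)C(C)C)cc1C)CCC=C(C)C | intermediate
9 | (2R)-2,8-dimethyl-2-(4-methylpent-3-en-1-yl)-6-(triisopropylsilyloxy)-2H-chromene | CC(C)=CCC[C@]1(C)C=Cc2cc(O[Si](C(C)C)(C(C)C)C(C)C)cc(C)c2O1 | intermediate
10 | (2E)-5-[(2R)-2,8-dimethyl-6-(triisopropylsilyloxy)-2H-chromen-2-yl]-2-methylpent-2-en-1-ol | OC/C(C)=C/CC[C@]1(C)C=Cc2cc(O[Si](C(C)C)(C(C)C)C(C)C)cc(C)c2O1 | intermediate
11 | (2R)-2-[(3E)-5-bromo-4-methylpent-3-en-1-yl]-2,8-dimethyl-6-(triisopropylsilyloxy)-2H-chromene | BrC/C(C)=C/CC[C@]1(C)C=Cc2cc(O[Si](C(C)C)(C(C)C)C(C)C)cc(C)c2O1 | intermediate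
12 | 5-bromo-2-methylpent-2-ene | CC(C)=CCCBr | starting material
13 | 3-(trimethylsilyl)prop-2-ynal | C[Si](C)(C)C#CC=O | starting material
14 | (4-methylpent-3-en-1-yl)magnesium bromide | CC(C)=CCC[Mg]Br | intermediate (not isolated)
15 | 7-methyl-1-(trimethylsilyl)oct-6-en-1-yn-3-ol (racemic) | CC(C)=CCCC(O)C#C[Si](C)(C)C | intermediate
16 | 7-methyloct-6-en-1-yn-3-ol (racemic) | CC(C)=CCCC(O)C#C | intermediate
17 | (10E)-13-[(2R)-2,8-dimethyl-6-(triisopropylsilyloxy)-2H-chromen-2-yl]-2,10-dimethyltrideca-2,10-dien-7-yn-6-ol (both C6 epimers) | CC(C)=CCCC(O)C#CC/C(C)=C/CC[C@]1(C)C=Cc2cc(O[Si](C(C)C)(C(C)C)C(C)C)cc(C)c2O1 | intermediate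
18 | methanesulfonate of 17 (both C6 epimers) | CC(C)=CCCC(OS(C)(=O)=O)C#CC/C(C)=C/CC[C@]1(C)C=Cc2cc(O[Si](C(C)C)(C(C)C)C(C)C)cc(C)c2O1 | intermediate
19 | ethyl{(10E)-13-[(2R)-2,8-dimethyl-6-(triisopropylsilyloxy)-2H-chromen-2-yl]-2,10-dimethyltrideca-2,6,7,10-tetraen-8-yl}zinc | CC(C)=CCCC=C=C([Zn]CC)C/C(C)=C/CC[C@]1(C)C=Cc2cc(O[Si](C(C)C)(C(C)C)C(C)C)cc(C)c2O1 | intermediate (not isolated)
20 | ethylzinc (6E)-9-[(2R)-2,8-dimethyl-6-(triisopropylsilyloxy)-2H-chromen-2-yl]-6-methyl-2-(4-methylpent-3-en-1-yl)non-6-en-3-ynoate | CC[Zn]OC(=O)C(CCC=C(C)C)C#CC/C(C)=C/CC[C@]1(C)C=Cc2cc(O[Si](C(C)C)(C(C)C)C(C)C)cc(C)c2O1 | intermediate (not isolated)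
21 | 5-{(2E)-5-[(2R)-2,8-dimethyl-6-(triisopropylsilyloxy)-2H-chromen-2-yl]-2-methylpent-2-en-1-yl}-3-(4-methylpent-3-en-1-yl)furan-2(3H)-one (both C3 epimers) | CC(C)=CCCC1C=C(C/C(C)=C/CC[C@]2(C)C=Cc3cc(O[Si](C(C)C)(C(C)C)C(C)C)cc(C)c3O2)OC1=O | intermediate
22 | (5R)-5-{(2E)-5-[(2R)-2,8-dimethyl-6-(triisopropylsilyloxy)-2H-chromen-2-yl]-2-methylpent-2-en-1-yl}-3-(4-methylpent-3-en-1-yl)furan-2(5H)-one | CC(C)=CCCC1=C[C@@H](C/C(C)=C/CC[C@]2(C)C=Cc3cc(O[Si](C(C)C)(C(C)C)C(C)C)cc(C)c3O2)OC1=O | intermediate
23 | 2'-epi-tuberatolide B = (5R)-5-{(2E)-5-[(2R)-6-hydroxy-2,8-dimethyl-2H-chromen-2-yl]-2-methylpent-2-en-1-yl}-3-(4-methylpent-3-en-1-yl)furan-2(5H)-one | CC(C)=CCCC1=C[C@@H](C/C(C)=C/CC[C@]2(C)C=Cc3cc(O)cc(C)c3O2)OC1=O | target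

**Step count**

Total: 14 steps. Longest linear sequence: 12 steps (steps 1–7 and 10–14, from 1).

**Steps most likely to fail, with fallbacks**

Step 12 (proposed new method). What may go wrong: capture of CO2 at the zinc-bearing carbon instead of the remote allene terminus, loss of the allenylzinc by protonation or by ethyl or hydride transfer, or drift of the first-formed furan-2(3H)-one into the conjugated isomer without stereocontrol. The fallback uses known chemistry, sets out from 11 and 12, comes back to the route at 22 and makes step 13 unnecessary; the lactone carbonyl then comes from CO, the ring oxygen from water and the C5 centre from chirality transfer. Bromide 12 and LiC≡CH·H2NCH2CH2NH2 in DMSO would give 6-methylhept-5-en-1-yne F1, and n-BuLi followed by Bu3SnCl would give tributyl(6-methylhept-5-en-1-yn-1-yl)stannane F2. Carbonylative Stille coupling of 11 with F2 (Pd2(dba)3, AsPh3, CO 3 atm, THF, 50 °C) would give the allyl alkynyl ketone F3. Asymmetric transfer hydrogenation with RuCl[(S,S)-TsDPEN](p-cymene) in 2-propanol would give the (S)-propargylic alcohol F4, and MsCl with Et3N its mesylate F5. Pd(PPh3)4, CO (1 atm) and water in THF would convert F5 into the allenic acid F6 by anti-SN2′ oxidative addition of zerovalent palladium, CO insertion with retention and hydrolysis. AgNO3 (10 mol %) in acetone would close F6 to 22 by anti-oxyargentation, with net inversion at the former carbinol carbon, so (S)-F4 should lead to (5R)-22.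

Step 13. What may go wrong: poor facial selectivity in the return of the proton to C5 (the chromene centre is too remote to help, so only the catalyst differentiates the faces), or the opposite sense of induction. The fallback sets out from 21 and comes back at 22. Et3N in CH2Cl2 would isomerise 21 without selectivity to 22 and its C5 epimer F7. Because of the fixed chromene centre these two are diastereomers, which would be separated by preparative HPLC on a chiral stationary phase. F7 would be equilibrated again with 22 by DBU (reversible deprotonation at C5 through the 2-oxidofuran) and recycled.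

Step 3. What may go wrong: slow addition–elimination at a fluoride that is flanked by a methyl group and deactivated by the para silyloxy group, attack of the alkoxide at silicon with loss of the protecting group, or addition of the alkoxide to the formyl group. The fallback sets out from 4 and comes back at 7. KOSiMe3 in THF followed by aqueous work-up would exchange fluoride for hydroxyl and give 2-hydroxy-3-methyl-5-(triisopropylsilyloxy)benzaldehyde F8. Palladium-catalysed asymmetric allylic etherification (Tsuji–Trost type) of F8 with geranyl methyl carbonate, Pd2(dba)3 and the enantiomer of N,N′-(cyclohexane-1,2-diyl)bis[2-(diphenylphosphino)benzamide] that leads to the (R)-ether would then give 7 by attack of the phenoxide at the more substituted end of the π-allyl complex. The quaternary centre is then set by the catalyst and (R)-linalool is no longer needed.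

**Further compounds**

F1 | step 12 | 6-methylhept-5-en-1-yne | C#CCCC=C(C)C
F2 | step 12 | tributyl(6-methylhept-5-en-1-yn-1-yl)stannane | CCCC[Sn](CCCC)(CCCC)C#CCCC=C(C)C
F3 | step 12 | (10E)-13-[(2R)-2,8-dimethyl-6-(triisopropylsilyloxy)-2H-chromen-2-yl]-2,10-dimethyltrideca-2,10-dien-6-yn-8-one | CC(C)=CCCC#CC(=O)C/C(C)=C/CC[C@]1(C)C=Cc2cc(O[Si](C(C)C)(C(C)C)C(C)C)cc(C)c2O1
F4 | step 12 | (8S,10E)-13-[(2R)-2,8-dimethyl-6-(triisopropylsilyloxy)-2H-chromen-2-yl]-2,10-dimethyltrideca-2,10-dien-6-yn-8-ol | CC(C)=CCCC#C[C@@H](O)C/C(C)=C/CC[C@]1(C)C=Cc2cc(O[Si](C(C)C)(C(C)C)C(C)C)cc(C)c2O1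
F5 | step 12 | methanesulfonate of F4 (8S) | CC(C)=CCCC#C[C@@H](OS(C)(=O)=O)C/C(C)=C/CC[C@]1(C)C=Cc2cc(O[Si](C(C)C)(C(C)C)C(C)C)cc(C)c2O1
F6 | step 12 | (aR,6E)-9-[(2R)-2,8-dimethyl-6-(triisopropylsilyloxy)-2H-chromen-2-yl]-6-methyl-2-(4-methylpent-3-en-1-yl)nona-2,3,6-trienoic acid | CC(C)=CCCC(C(=O)O)=[C@@]=C([H])C/C(C)=C/CC[C@]1(C)C=Cc2cc(O[Si](C(C)C)(C(C)C)C(C)C)cc(C)c2O1
F7 | step 13 | (5S)-epimer of 22 | CC(C)=CCCC1=C[C@H](C/C(C)=C/CC[C@]2(C)C=Cc3cc(O[Si](C(C)C)(C(C)C)C(C)C)cc(C)c3O2)OC1=O
F8 | step 3 | 2-hydroxy-3-methyl-5-(triisopropylsilyloxy)benzaldehyde | Cc1cc(O[Si](C(C)C)(C(C)C)C(C)C)cc(C=O)c1O
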